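**Plan**

1. Locants: the right half is numbered as azulene (C1 = C(OH)CH3 of the cyclopentane, C3a/C8a = ring fusion, C4 = C(CH3)2, C5 = alkene carbon carrying the CH2CH2 linker, C6 = alkene carbon carrying CH3, C7 = allylic CHOH). The left half is numbered as 1-benzoxepine (O1, C2 = C(CH3)2, C3 = CHOH, C5a/C9a = ring fusion, C6 = CH carrying the linker, C7 = C(OH)CH3).
2. Cuts: (a) C1–C8a, the last ring bond. The carbinol carbons C1 and C7 lie 1,4 to each other across the fusion carbon C8a, so with both as ketones C8a is the β-carbon of a C7 enone and C1 a ketyl donor. This is the retron of a reductive ketone–enone cyclization of a cross-conjugated cyclohepta-2,6-dienone with a 3-oxobutyl chain on C3a. (b) Linker–C5, by 1,2-addition of a left-half alkylcerium to a seven-membered vinylogous ester with transposition. (c) Left half: C5a–C6 and O1–C2 in one bis-epoxide cascade. (d) Seven-membered ring: C8=C8a (metathesis), C6–C7 (aldol), C5–C6 (ketone synthesis), C3a–C4 (Ireland–Claisen).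
3. Forward order: oxepane and cyclohexane together (step 5); cycloheptene (step 16); union of the halves (step 19); cyclopentane last (step 20); carbonyl reduction (step 21).
4. Stereochemistry: Shi epoxidation sets C3, C5a and C9a of the left half; the chair transition state and equilibration set C6; equatorial methyl addition sets left C7. Right-half C3a comes from (S)-but-3-yn-2-ol by chirality transfer in the Ireland–Claisen step; C8a and C1 are set in the key step under control of C3a; right-half C7 by CBS reduction.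

Key step: step 20

**Left half**

Step 1
Reactants: 1 geranyl bromide; 2 dimethyl (2-oxopropyl)phosphonate
Product: 4 dimethyl [(5E)-6,10-dimethyl-2-oxoundeca-5,9-dien-1-yl]phosphonate, via phosphonate dianion 3 (not isolated)
Conditions: NaH, THF, 0 °C; n-BuLi, 0 °C; then 1, 0 °C → rt; H2O
Reagents that add atoms: none
Why: The 1,3-dianion of a β-keto phosphonate is alkylated at its more basic terminal carbon by the primary allylic bromide (dianion γ-alkylation), and the E-alkene is untouched.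

Step 2
Reactants: 4 β-keto phosphonate; 5 (benzyloxy)acetaldehyde
Product: 6 (2E,7E)-1-(benzyloxy)-8,12-dimethyltrideca-2,7,11-trien-4-one
Conditions: LiCl, i-Pr2NEt, MeCN, rt
Reagents that add atoms: none
Why: Horner–Wadsworth–Emmons olefination under the mild LiCl/amine conditions gives the E-enone and tolerates the α-alkoxy aldehyde.

Step 3
Reactants: 6 trienone
Product: 7 (4E)-6-(benzyloxy)-1-[(2R,3R)-3-{2-[(2R)-3,3-dimethyloxiran-2-yl]ethyl}-3-methyloxiran-2-yl]hex-4-en-3-one
Conditions: Shi ketone from D-fructose (1,2:4,5-di-O-isopropylidene-β-D-erythro-2,3-hexodiulo-2,6-pyranose), Oxone (2KHSO5·KHSO4·K2SO4), K2CO3, Bu4NHSO4, MeCN–CH2(OMe)2–aq. buffer (pH 10.5), 0 °C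
Reagents that add atoms: potassium peroxymonosulfate, [K+].[O-]S(=O)(=O)OO
Why: Shi asymmetric epoxidation oxidizes only the two electron-rich trisubstituted alkenes (the enone alkene is inert to the dioxirane) through a spiro transition state that delivers oxygen to the same face of each, which should give the R configuration at both epoxide CH carbons and 2R,3R at the internal epoxide.

Step 4
Reactants: 7 diepoxy enone
Product: 8 {[(3Z)-6-(benzyloxy)-1-[(2R,3R)-3-{2-[(2R)-3,3-dimethyloxiran-2-yl]ethyl}-3-methyloxiran-2-yl]hex-3-en-3-yl]oxy}triethylsilane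
Conditions: RhCl(PPh3)3 (2 mol%), Et3SiH, toluene, 50 °C
Reagents that add atoms: triethylsilane, CC[SiH](CC)CC
Why: Rhodium-catalysed 1,4-hydrosilylation of the enone through its s-cis conformer should give the Z silyl enol ether regiospecifically on the side of the former alkene, which fixes the α-carbon that acts as nucleophile in step 5; epoxides and benzyl ether are inert.

Step 5
Reactants: 8 diepoxy silyl enol ether
Product: 9 (3R,5aR,6R,9aR)-6-[2-(benzyloxy)ethyl]-2,2,5a-trimethyl-3-[(triethylsilyl)oxy]-3,4,5,5a,6,8,9,9a-octahydro-1-benzoxepin-7(2H)-one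
Conditions: Et3SiOTf (0.3 equiv), 2,6-di-tert-butyl-4-methylpyridine, CH2Cl2, −78 °C; then DBU (cat.), rt
Reagents that add atoms: none
Why: Silyl-triflate-initiated tandem oxa-/carbacyclization of a 1,5-bis-epoxide, in which the silylated terminal epoxide is opened at its tertiary carbon by the oxygen of the internal epoxide and the resulting epoxonium ion is opened with inversion at its tertiary carbon by the silyl enol ether through a chair transition state; the E-derived epoxide therefore gives the trans ring fusion, C3 and C9a keep their epoxide configurations, the Z enol ether places the side chain equatorial at C6 (also the thermodynamic epimer, secured by the DBU equilibration), and the silyl triflate released from the enol ether carries the chain.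

Step 6
Reactants: 9 bicyclic ketone
Product: 10 (3R,5aR,6R,7S,9aR)-6-[2-(benzyloxy)ethyl]-2,2,5a,7-tetramethyl-3-[(triethylsilyl)oxy]decahydro-1-benzoxepin-7-ol
Conditions: MeMgBr, CeCl3, THF, −78 °C
Reagents that add atoms: methylmagnesium bromide, C[Mg]Br
Why: Cerium-moderated Grignard addition suppresses enolization, and the methyl group should enter from the equatorial direction because the axial face is blocked 1,3-diaxially by the angular C5a methyl, giving the axial tertiary alcohol (7S).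

Step 7
Reactants: 10 tertiary alcohol
Product: 11 (3R,5aR,6R,7S,9aR)-6-[2-(benzyloxy)ethyl]-2,2,5a,7-tetramethyl-3,7-bis[(triethylsilyl)oxy]decahydro-1-benzoxepine
Conditions: Et3SiOTf, 2,6-lutidine, CH2Cl2, 0 °C → rt
Reagents that add atoms: triethylsilyl trifluoromethanesulfonate, CC[Si](CC)(CC)OS(=O)(=O)C(F)(F)F
Why: A silyl triflate with a hindered pyridine base silylates even hindered tertiary alcohols, and the protection is needed so that the later primary iodide cannot be displaced intramolecularly to a tetrahydrofuran.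

Step 8
Reactants: 11 benzyl ether
Product: 12 2-[(3R,5aR,6R,7S,9aR)-2,2,5a,7-tetramethyl-3,7-bis[(triethylsilyl)oxy]decahydro-1-benzoxepin-6-yl]ethan-1-ol
Conditions: H2 (1 atm), Pd/C, EtOAc, rt
Reagents that add atoms: none
Why: Hydrogenolysis of the benzyl ether over palladium in a non-protic solvent should leave both triethylsilyl ethers intact, and no alkene is present.

Step 9
Reactants: 12 primary alcohol
Product: 13 (3R,5aR,6R,7S,9aR)-6-(2-iodoethyl)-2,2,5a,7-tetramethyl-3,7-bis[(triethylsilyl)oxy]decahydro-1-benzoxepine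
Conditions: I2, PPh3, imidazole, CH2Cl2, 0 °C → rt
Reagents that add atoms: iodine, II
Why: Appel-type iodination converts the unhindered primary alcohol into the iodide under buffered conditions that spare the silyl ethers.

**Right half**

Step 10
Reactants: 14 (2S)-but-3-yn-2-ol; 15 2-(2-bromoethyl)-2-methyl-1,3-dioxolane
Product: 17 (2S)-6-(2-methyl-1,3-dioxolan-2-yl)hex-3-yn-2-ol, via dilithium alkynolate 16 (not isolated)
Conditions: n-BuLi (2.1 equiv), THF, −78 → 0 °C; DMPU; then 15, 0 °C → rt; H2O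
Reagents that add atoms: none
Why: The C,O-dilithio derivative of the propargylic alcohol is alkylated at the acetylide carbon by the primary bromide (acetylide alkylation), and the stereocentre is not involved.

Step 11
Reactants: 17 propargylic alcohol
Product: 18 (2S,3E)-6-(2-methyl-1,3-dioxolan-2-yl)hex-3-en-2-ol
Conditions: NaAlH2(OCH2CH2OCH3)2, THF, 0 °C → rt; aq. sodium potassium tartrate
Reagents that add atoms: none
Why: Hydroxyl-directed trans-hydroalumination of a propargylic alcohol gives the E-allylic alcohol, and the ketal is inert.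

Step 12
Reactants: 18 allylic alcohol; 19 2-methylpropanoyl chloride
Product: 20 (2S,3E)-6-(2-methyl-1,3-dioxolan-2-yl)hex-3-en-2-yl 2-methylpropanoate
Conditions: pyridine, DMAP (cat.), CH2Cl2, 0 °C
Reagents that add atoms: none
Why: Standard DMAP-catalysed acylation of a secondary alcohol with an acid chloride.

Step 13
Reactants: 20 allylic isobutyrate
Product: 23 (3R,4E)-2,2-dimethyl-3-[2-(2-methyl-1,3-dioxolan-2-yl)ethyl]hex-4-enoic acid, via silyl ketene acetal 21 (not isolated), via trimethylsilyl ester 22 (not isolated)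
Conditions: LiN(i-Pr)2, THF, −78 °C; Me3SiCl–Et3N; −78 → 60 °C; aq. NaOH, then citric acid (pH 4)
Reagents that add atoms: none
Why: Ireland–Claisen rearrangement, in which the isobutyrate gives a single symmetrical silyl ketene acetal that rearranges through a chair transition state with the carbinol methyl equatorial, so the S,E-allylic ester should transfer its chirality to the new tertiary centre (3R) next to the new gem-dimethyl carbon.

Step 14
Reactants: 23 carboxylic acid
Product: 25 (5R,6E)-4,4-dimethyl-5-[2-(2-methyl-1,3-dioxolan-2-yl)ethyl]oct-6-en-3-one, via dilithium gem-diolate 24 (not isolated)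
Conditions: EtLi (2.2 equiv), Et2O, 0 °C → rt; H2O
Reagents that add atoms: ethyllithium, [Li]CC
Why: Addition of an alkyllithium to a lithium carboxylate stops at the dilithium gem-diolate, which gives the ketone on hydrolysis, and the neighbouring quaternary carbon prevents over-addition.

Step 15
Reactants: 25 ethyl ketone; 26 acrolein
Product: 28 (7R,8E)-3-hydroxy-4,6,6-trimethyl-7-[2-(2-methyl-1,3-dioxolan-2-yl)ethyl]deca-1,8-dien-5-one (mixture at C3 and C4), via lithium enolate 27 (not isolated)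
Conditions: LiN(i-Pr)2, THF, −78 °C; then 26, −78 °C; H2O
Reagents that add atoms: none
Why: The ketone can enolize only on its ethyl side because the other α-carbon is quaternary, and the lithium enolate adds 1,2 to acrolein at low temperature (aldol addition); the two new stereocentres are removed again in steps 17 to 19.

Step 16
Reactants: 28 aldol adduct
Product: 29 (6R)-3-hydroxy-2,7,7-trimethyl-6-[2-(2-methyl-1,3-dioxolan-2-yl)ethyl]cyclohept-4-en-1-one (mixture at C2 and C3)
Conditions: second-generation Grubbs catalyst RuCl2(PCy3)(H2IMes)(=CHPh) (5 mol%), CH2Cl2, 40 °C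
Reagents that add atoms: none
Why: Ring-closing metathesis closes the seven-membered ring as the cis-alkene, helped by the gem-dimethyl group, the propenyl terminus leaves as propene, and C6 is not touched.

Step 17
Reactants: 29 hydroxy ketone
Product: 30 (6R)-2,7,7-trimethyl-6-[2-(2-methyl-1,3-dioxolan-2-yl)ethyl]cyclohept-4-ene-1,3-dione
Conditions: Dess–Martin periodinane, NaHCO3, CH2Cl2, rt
Reagents that add atoms: none
Why: Dess–Martin oxidation of a β-hydroxy ketone gives the 1,3-diketone under buffered conditions without retro-aldol cleavage or loss of the ketal.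

Step 18
Reactants: 30 ene-dione
Product: 31 (6R)-3-methoxy-2,7,7-trimethyl-6-[2-(2-methyl-1,3-dioxolan-2-yl)ethyl]cyclohepta-2,4-dien-1-one
Conditions: Me2SO4, K2CO3, acetone, reflux
Reagents that add atoms: dimethyl sulfate, COS(=O)(=O)OC
Why: O-Alkylation of the 2-methyl-1,3-diketone enolate with a hard electrophile should occur at the less hindered oxygen remote from the gem-dimethyl carbon, which also gives the linearly conjugated dienone, so that the carbonyl left over is the one attacked in step 19.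

**Union and end game**

Step 19
Reactants: 13 left-half iodide; 31 seven-membered vinylogous ester
Product: 35 (5R)-3-{2-[(3R,5aR,6R,7S,9aR)-3,7-dihydroxy-2,2,5a,7-tetramethyldecahydro-1-benzoxepin-6-yl]ethyl}-2,4,4-trimethyl-5-(3-oxobutyl)cyclohepta-2,6-dien-1-one, via alkyllithium 32 (not isolated), via alkylcerium dichloride 33 (not isolated), via tertiary carbinol 34 (not isolated)
Conditions: 13, t-BuLi (2 equiv per 13), Et2O–pentane, −78 °C; CeCl3 (anhydrous), THF, −78 °C; then 31, −78 → −20 °C; then 2 M aq. HCl–MeOH–THF, rt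
Reagents that add atoms: water, O
Why: Iodine–lithium exchange and transmetalation give a weakly basic alkylcerium that should add 1,2 to the hindered carbonyl of the vinylogous ester, and aqueous acid then converts the tertiary allylic alcohol and enol ether into the transposed cross-conjugated dienone (Stork–Danheiser sequence) while also cleaving the dioxolane and both triethylsilyl ethers; no stereocentre is formed or touched.

Step 20
Reactants: 35 dienone methyl ketone
Product: 37 (3R,3aR,8aR)-7-{2-[(3R,5aR,6R,7S,9aR)-3,7-dihydroxy-2,2,5a,7-tetramethyldecahydro-1-benzoxepin-6-yl]ethyl}-3-hydroxy-3,6,8,8-tetramethyl-2,3,3a,4,8,8a-hexahydroazulen-5(1H)-one, via samarium enolate 36 (not isolated)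
Conditions: SmI2 (2.5 equiv), t-BuOH (3 equiv), THF, −78 → −40 °C; aq. NH4Cl
Reagents that add atoms: none
Why: Electron transfer from divalent samarium to 35 (to the side-chain ketone, or to the dienone followed by attack of its β-carbon radical on the ketone, the two paths converging) joins the ketone carbon to the β-carbon of the disubstituted enone, and a second electron turns the resulting α-keto radical into the trivalent samarium enolate 36, which tert-butanol protonates at C8 (azulene locants of the final product here and below) to return the C5=C6–C7=O enone while shielding it from over-reduction. The closest known reaction type is the samarium diiodide ketyl–olefin cyclization of ketones onto α,β-unsaturated carbonyl acceptors. The cyclopentane closes in the 5-exo-trig mode by forming C1–C8a. C8a is set by the three-atom tether fixed on C3a, which can reach only the same face of the seven-membered ring and so gives the cis ring fusion; C1 is set by the bulky samarium-bound ketyl oxygen, which should turn away from the seven-membered ring (anti to C8), leaving the methyl group on the concave face and the hydroxyl cis to H8a. The step needs a choice between the two enone β-carbons of the cross-conjugated dienone, and here only C8a lies within reach of the tether, while C5 is tetrasubstituted and remote.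

Step 21
Reactants: 37 hydroazulenone
Product: 38 (1R,3aR,7S,8aR)-5-{2-[(3R,5aR,6R,7S,9aR)-3,7-dihydroxy-2,2,5a,7-tetramethyldecahydro-1-benzoxepin-6-yl]ethyl}-1,4,4,6-tetramethyl-1,2,3,3a,4,7,8,8a-octahydroazulene-1,7-diol
Conditions: (R)-2-methyl-CBS-oxazaborolidine (1 equiv), BH3·SMe2 (excess), THF, −30 °C; MeOH
Reagents that add atoms: none
Why: Corey–Bakshi–Shibata reduction, in which the (R)-oxazaborolidine, with the tetrasubstituted alkenyl carbon as the large and the CH2 as the small carbonyl substituent, should deliver hydride to the face that gives the 7S allylic alcohol, which is also the convex (H8a) face of the cis-fused bicycle; the free hydroxyls are accommodated by excess borane.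

**Compound list**

1 | geranyl bromide, (2E)-1-bromo-3,7-dimethylocta-2,6-diene | CC(C)=CCC/C(C)=C/CBr | starting material
2 | dimethyl (2-oxopropyl)phosphonate | COP(=O)(OC)CC(C)=O | starting material
3 | sodium lithium 1,3-dianion of 2 | COP(=O)(OC)[CH-]C(=O)[CH2-].[Na+].[Li+] | intermediate
4 | dimethyl [(5E)-6,10-dimethyl-2-oxoundeca-5,9-dien-1-yl]phosphonate | COP(=O)(OC)CC(=O)CC/C=C(\C)CCC=C(C)C | intermediate
5 | (benzyloxy)acetaldehyde | O=CCOCc1ccccc1 | starting material
6 | (2E,7E)-1-(benzyloxy)-8,12-dimethyltrideca-2,7,11-trien-4-one | O=C(/C=C/COCc1ccccc1)CC/C=C(\C)CCC=C(C)C | intermediate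
7 | (4E)-6-(benzyloxy)-1-[(2R,3R)-3-{2-[(2R)-3,3-dimethyloxiran-2-yl]ethyl}-3-methyloxiran-2-yl]hex-4-en-3-one | O=C(/C=C/COCc1ccccc1)CC[C@H]1O[C@]1(C)CC[C@H]1OC1(C)C | intermediate
8 | {[(3Z)-6-(benzyloxy)-1-[(2R,3R)-3-{2-[(2R)-3,3-dimethyloxiran-2-yl]ethyl}-3-methyloxiran-2-yl]hex-3-en-3-yl]oxy}triethylsilane | O(Cc1ccccc1)CC/C=C(\O[Si](CC)(CC)CC)CC[C@H]1O[C@]1(C)CC[C@H]1OC1(C)C | intermediate
9 | (3R,5aR,6R,9aR)-6-[2-(benzyloxy)ethyl]-2,2,5a-trimethyl-3-[(triethylsilyl)oxy]-3,4,5,5a,6,8,9,9a-octahydro-1-benzoxepin-7(2H)-one | O(Cc1ccccc1)CC[C@@H]1[C@@]2(C)CC[C@@H](O[Si](CC)(CC)CC)C(C)(C)O[C@@H]2CCC1=O | intermediate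
10 | (3R,5aR,6R,7S,9aR)-6-[2-(benzyloxy)ethyl]-2,2,5a,7-tetramethyl-3-[(triethylsilyl)oxy]decahydro-1-benzoxepin-7-ol | O(Cc1ccccc1)CC[C@@H]1[C@@]2(C)CC[C@@H](O[Si](CC)(CC)CC)C(C)(C)O[C@@H]2CC[C@]1(C)O | intermediate
11 | (3R,5aR,6R,7S,9aR)-6-[2-(benzyloxy)ethyl]-2,2,5a,7-tetramethyl-3,7-bis[(triethylsilyl)oxy]decahydro-1-benzoxepine | O(Cc1ccccc1)CC[C@@H]1[C@@]2(C)CC[C@@H](O[Si](CC)(CC)CC)C(C)(C)O[C@@H]2CC[C@]1(C)O[Si](CC)(CC)CC | intermediate
12 | 2-[(3R,5aR,6R,7S,9aR)-2,2,5a,7-tetramethyl-3,7-bis[(triethylsilyl)oxy]decahydro-1-benzoxepin-6-yl]ethan-1-ol | OCC[C@@H]1[C@@]2(C)CC[C@@H](O[Si](CC)(CC)CC)C(C)(C)O[C@@H]2CC[C@]1(C)O[Si](CC)(CC)CC | intermediate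
13 | (3R,5aR,6R,7S,9aR)-6-(2-iodoethyl)-2,2,5a,7-tetramethyl-3,7-bis[(triethylsilyl)oxy]decahydro-1-benzoxepine | ICC[C@@H]1[C@@]2(C)CC[C@@H](O[Si](CC)(CC)CC)C(C)(C)O[C@@H]2CC[C@]1(C)O[Si](CC)(CC)CC | intermediate
14 | (2S)-but-3-yn-2-ol | C[C@H](O)C#C | starting material
15 | 2-(2-bromoethyl)-2-methyl-1,3-dioxolane | CC1(CCBr)OCCO1 | starting material
16 | dilithium salt of 14 (alkoxide and acetylide) | C[C@H]([O-])C#[C-].[Li+].[Li+] | intermediate
17 | (2S)-6-(2-methyl-1,3-dioxolan-2-yl)hex-3-yn-2-ol | C[C@H](O)C#CCCC1(C)OCCO1 | intermediate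
18 | (2S,3E)-6-(2-methyl-1,3-dioxolan-2-yl)hex-3-en-2-ol | C[C@H](O)/C=C/CCC1(C)OCCO1 | intermediate
19 | 2-methylpropanoyl chloride | CC(C)C(Cl)=O | starting material
20 | (2S,3E)-6-(2-methyl-1,3-dioxolan-2-yl)hex-3-en-2-yl 2-methylpropanoate | C[C@H](OC(=O)C(C)C)/C=C/CCC1(C)OCCO1 | intermediate
21 | trimethyl{[2-methyl-1-{[(2S,3E)-6-(2-methyl-1,3-dioxolan-2-yl)hex-3-en-2-yl]oxy}prop-1-en-1-yl]oxy}silane | C[C@H](OC(O[Si](C)(C)C)=C(C)C)/C=C/CCC1(C)OCCO1 | intermediate
22 | trimethylsilyl (3R,4E)-2,2-dimethyl-3-[2-(2-methyl-1,3-dioxolan-2-yl)ethyl]hex-4-enoate | C[Si](C)(C)OC(=O)C(C)(C)[C@H](CCC1(C)OCCO1)/C=C/C | intermediate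
23 | (3R,4E)-2,2-dimethyl-3-[2-(2-methyl-1,3-dioxolan-2-yl)ethyl]hex-4-enoic acid | OC(=O)C(C)(C)[C@H](CCC1(C)OCCO1)/C=C/C | intermediate
24 | dilithium gem-diolate from 23 and ethyllithium | CCC([O-])([O-])C(C)(C)[C@H](CCC1(C)OCCO1)/C=C/C.[Li+].[Li+] | intermediate
25 | (5R,6E)-4,4-dimethyl-5-[2-(2-methyl-1,3-dioxolan-2-yl)ethyl]oct-6-en-3-one | CCC(=O)C(C)(C)[C@H](CCC1(C)OCCO1)/C=C/C | intermediate
26 | acrolein (prop-2-enal) | C=CC=O | starting material
27 | lithium (Z)-enolate of 25 | C/C=C(\[O-])C(C)(C)[C@H](CCC1(C)OCCO1)/C=C/C.[Li+] | intermediate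
28 | (7R,8E)-3-hydroxy-4,6,6-trimethyl-7-[2-(2-methyl-1,3-dioxolan-2-yl)ethyl]deca-1,8-dien-5-one (mixture at C3, C4) | C=CC(O)C(C)C(=O)C(C)(C)[C@H](CCC1(C)OCCO1)/C=C/C | intermediate
29 | (6R)-3-hydroxy-2,7,7-trimethyl-6-[2-(2-methyl-1,3-dioxolan-2-yl)ethyl]cyclohept-4-en-1-one (mixture at C2, C3) | CC1C(O)C=C[C@@H](CCC2(C)OCCO2)C(C)(C)C1=O | intermediate
30 | (6R)-2,7,7-trimethyl-6-[2-(2-methyl-1,3-dioxolan-2-yl)ethyl]cyclohept-4-ene-1,3-dione | CC1C(=O)C=C[C@@H](CCC2(C)OCCO2)C(C)(C)C1=O | intermediate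
31 | (6R)-3-methoxy-2,7,7-trimethyl-6-[2-(2-methyl-1,3-dioxolan-2-yl)ethyl]cyclohepta-2,4-dien-1-one | COC1=C(C)C(=O)C(C)(C)[C@H](CCC2(C)OCCO2)C=C1 | intermediate
32 | alkyllithium from 13 (Li in place of I) | [Li]CC[C@@H]1[C@@]2(C)CC[C@@H](O[Si](CC)(CC)CC)C(C)(C)O[C@@H]2CC[C@]1(C)O[Si](CC)(CC)CC | intermediate
33 | alkylcerium dichloride from 32 | Cl[Ce](Cl)CC[C@@H]1[C@@]2(C)CC[C@@H](O[Si](CC)(CC)CC)C(C)(C)O[C@@H]2CC[C@]1(C)O[Si](CC)(CC)CC | intermediate
34 | tertiary carbinol from 1,2-addition of 33 to 31 (mixture at the carbinol carbon) | COC1=C(C)C(O)(CC[C@@H]2[C@@]3(C)CC[C@@H](O[Si](CC)(CC)CC)C(C)(C)O[C@@H]3CC[C@]2(C)O[Si](CC)(CC)CC)C(C)(C)[C@H](CCC2(C)OCCO2)C=C1 | intermediate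
35 | (5R)-3-{2-[(3R,5aR,6R,7S,9aR)-3,7-dihydroxy-2,2,5a,7-tetramethyldecahydro-1-benzoxepin-6-yl]ethyl}-2,4,4-trimethyl-5-(3-oxobutyl)cyclohepta-2,6-dien-1-one | CC1=C(CC[C@@H]2[C@@]3(C)CC[C@@H](O)C(C)(C)O[C@@H]3CC[C@]2(C)O)C(C)(C)[C@H](CCC(C)=O)C=CC1=O | intermediate
36 | bis(diiodosamarium) derivative of cyclized 35 (tertiary alkoxide and dienolate) | CC1=C(CC[C@@H]2[C@@]3(C)CC[C@@H](O)C(C)(C)O[C@@H]3CC[C@]2(C)O)C(C)(C)[C@@H]2CC[C@@](C)(O[Sm](I)I)[C@@H]2C=C1O[Sm](I)I | intermediate
37 | (3R,3aR,8aR)-7-{2-[(3R,5aR,6R,7S,9aR)-3,7-dihydroxy-2,2,5a,7-tetramethyldecahydro-1-benzoxepin-6-yl]ethyl}-3-hydroxy-3,6,8,8-tetramethyl-2,3,3a,4,8,8a-hexahydroazulen-5(1H)-one | CC1=C(CC[C@@H]2[C@@]3(C)CC[C@@H](O)C(C)(C)O[C@@H]3CC[C@]2(C)O)C(C)(C)[C@@H]2CC[C@@](C)(O)[C@@H]2CC1=O | intermediate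
38 | (1R,3aR,7S,8aR)-5-{2-[(3R,5aR,6R,7S,9aR)-3,7-dihydroxy-2,2,5a,7-tetramethyldecahydro-1-benzoxepin-6-yl]ethyl}-1,4,4,6-tetramethyl-1,2,3,3a,4,7,8,8a-octahydroazulene-1,7-diol | CC1=C(CC[C@@H]2[C@@]3(C)CC[C@@H](O)C(C)(C)O[C@@H]3CC[C@]2(C)O)C(C)(C)[C@@H]2CC[C@@](C)(O)[C@@H]2C[C@@H]1O | target

**Count and risks**

Total step count: 21. Longest linear sequence: 12 steps (steps 1–9 or 10–18, then 19–21).

Steps most likely to fail:

Step 20. The electron may be taken up by the cross-conjugated dienone and end in plain 1,4-reduction or reductive dimerization instead of ring closure, or the facial selectivity at the new carbinol carbon may be poor. The fallback sets out from 35 and comes back at 37, and forms the same radical by hydrogen-atom transfer instead of electron transfer. Treating 35 with t-BuMe2SiOTf and Et3N (CH2Cl2, −78 → 0 °C) should silylate the secondary hydroxyl and convert the side-chain ketone into its silyl enol ether, (5R)-5-{3-[(tert-butyldimethylsilyl)oxy]but-3-en-1-yl}-3-{2-[(3R,5aR,6R,7S,9aR)-3-[(tert-butyldimethylsilyl)oxy]-7-hydroxy-2,2,5a,7-tetramethyldecahydro-1-benzoxepin-6-yl]ethyl}-2,4,4-trimethylcyclohepta-2,6-dien-1-one F1; the regioisomeric internal enol ether would lead to the same radical. Fe(acac)3 and PhSiH3 in EtOH–ethylene glycol at 60 °C (hydrogen-atom-transfer-initiated radical conjugate addition) should then close the ring 5-exo onto the enone to the silyl ether (3R,3aR,8aR)-3-[(tert-butyldimethylsilyl)oxy]-7-{2-[(3R,5aR,6R,7S,9aR)-3-[(tert-butyldimethylsilyl)oxy]-7-hydroxy-2,2,5a,7-tetramethyldecahydro-1-benzoxepin-6-yl]ethyl}-3,6,8,8-tetramethyl-2,3,3a,4,8,8a-hexahydroazulen-5(1H)-one F2. HF·pyridine in THF removes both silyl groups and gives 37.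

Step 19. The carbonyl of 31 is flanked by the gem-dimethyl carbon and a methylated enol ether carbon, so 1,2-addition may be overtaken by 1,6-addition or deprotonation, and the acid treatment may start other acid-catalysed changes before all protecting groups are off. The fallback sets out from 13 and 29 and comes back at 35; it makes the linker–C5 bond by B-alkyl Suzuki–Miyaura coupling instead of carbonyl addition.
- Left partner: elimination of 13 with KOt-Bu (THF, 0 °C) should give (3R,5aR,6R,7S,9aR)-6-ethenyl-2,2,5a,7-tetramethyl-3,7-bis[(triethylsilyl)oxy]decahydro-1-benzoxepine F3. Hydroboration with 9-BBN (THF, rt) gives the B-alkyl-9-borabicyclo[3.3.1]nonane F4, used in solution.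
- Right partner: 29 is silylated (Et3SiCl, imidazole, DMF) to (6R)-2,7,7-trimethyl-6-[2-(2-methyl-1,3-dioxolan-2-yl)ethyl]-3-[(triethylsilyl)oxy]cyclohept-4-en-1-one F5. Its only possible enolate (KN(SiMe3)2, THF, −78 °C; PhNTf2) gives the enol triflate (6R)-2,7,7-trimethyl-6-[2-(2-methyl-1,3-dioxolan-2-yl)ethyl]-3-[(triethylsilyl)oxy]cyclohepta-1,4-dien-1-yl trifluoromethanesulfonate F6.
- Coupling and return: F4 and F6 with PdCl2(dppf), AsPh3 and Cs2CO3 in DMF–THF–H2O should give the coupled tris(triethylsilyl) ether F7. Bu4NF (THF) gives the triol ketal F8. MnO2 (CH2Cl2) oxidizes only the doubly allylic alcohol, giving the dienone ketal F9. 1 M aq. HCl in THF then frees the methyl ketone and gives 35.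

Step 5. The cascade may start at the internal instead of the terminal epoxide, may stop after the first ring through loss of the labile silyl enol ether, or may open the second epoxide in the exo mode. The fallback sets out from 4 and comes back at 9; it uses the doubly activated carbon of the β-keto phosphonate itself as the terminating nucleophile and attaches the side chain afterwards. Shi epoxidation of 4 (same ketone, buffered at pH 8 to keep the phosphonate un-ionized) should give dimethyl {4-[(2R,3R)-3-{2-[(2R)-3,3-dimethyloxiran-2-yl]ethyl}-3-methyloxiran-2-yl]-2-oxobutyl}phosphonate F10. Et3SiOTf (1.1 equiv) and 2,6-di-tert-butyl-4-methylpyridine (CH2Cl2, −78 °C) should give the bicyclic β-keto phosphonate F11, with the C3, C5a and C9a configurations of 9. Horner–Wadsworth–Emmons reaction of F11 with 5 (LiCl, DBU, MeCN) gives (3R,5aR,9aR)-6-[2-(benzyloxy)ethylidene]-2,2,5a-trimethyl-3-[(triethylsilyl)oxy]-3,4,5,5a,6,8,9,9a-octahydro-1-benzoxepin-7(2H)-one F12. Conjugate reduction with [(Ph3P)CuH]6 and PhSiH3 (toluene), followed by DBU equilibration at C6, gives 9.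

Further compounds
F1 | step 20 | (5R)-5-{3-[(tert-butyldimethylsilyl)oxy]but-3-en-1-yl}-3-{2-[(3R,5aR,6R,7S,9aR)-3-[(tert-butyldimethylsilyl)oxy]-7-hydroxy-2,2,5a,7-tetramethyldecahydro-1-benzoxepin-6-yl]ethyl}-2,4,4-trimethylcyclohepta-2,6-dien-1-one | CC1=C(CC[C@@H]2[C@@]3(C)CC[C@@H](O[Si](C)(C)C(C)(C)C)C(C)(C)O[C@@H]3CC[C@]2(C)O)C(C)(C)[C@H](CCC(=C)O[Si](C)(C)C(C)(C)C)C=CC1=O
F2 | step 20 | (3R,3aR,8aR)-3-[(tert-butyldimethylsilyl)oxy]-7-{2-[(3R,5aR,6R,7S,9aR)-3-[(tert-butyldimethylsilyl)oxy]-7-hydroxy-2,2,5a,7-tetramethyldecahydro-1-benzoxepin-6-yl]ethyl}-3,6,8,8-tetramethyl-2,3,3a,4,8,8a-hexahydroazulen-5(1H)-one | CC1=C(CC[C@@H]2[C@@]3(C)CC[C@@H](O[Si](C)(C)C(C)(C)C)C(C)(C)O[C@@H]3CC[C@]2(C)O)C(C)(C)[C@@H]2CC[C@@](C)(O[Si](C)(C)C(C)(C)C)[C@@H]2CC1=O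
F3 | step 19 | (3R,5aR,6R,7S,9aR)-6-ethenyl-2,2,5a,7-tetramethyl-3,7-bis[(triethylsilyl)oxy]decahydro-1-benzoxepine | C=C[C@@H]1[C@@]2(C)CC[C@@H](O[Si](CC)(CC)CC)C(C)(C)O[C@@H]2CC[C@]1(C)O[Si](CC)(CC)CC
F4 | step 19 | 9-{2-[(3R,5aR,6R,7S,9aR)-2,2,5a,7-tetramethyl-3,7-bis[(triethylsilyl)oxy]decahydro-1-benzoxepin-6-yl]ethyl}-9-borabicyclo[3.3.1]nonane | C1CCC2CCCC1B2CC[C@@H]1[C@@]2(C)CC[C@@H](O[Si](CC)(CC)CC)C(C)(C)O[C@@H]2CC[C@]1(C)O[Si](CC)(CC)CC
F5 | step 19 | (6R)-2,7,7-trimethyl-6-[2-(2-methyl-1,3-dioxolan-2-yl)ethyl]-3-[(triethylsilyl)oxy]cyclohept-4-en-1-one (mixture at C2, C3) | CC1C(O[Si](CC)(CC)CC)C=C[C@@H](CCC2(C)OCCO2)C(C)(C)C1=O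
F6 | step 19 | (6R)-2,7,7-trimethyl-6-[2-(2-methyl-1,3-dioxolan-2-yl)ethyl]-3-[(triethylsilyl)oxy]cyclohepta-1,4-dien-1-yl trifluoromethanesulfonate (mixture at C3) | CC1=C(OS(=O)(=O)C(F)(F)F)C(C)(C)[C@H](CCC2(C)OCCO2)C=CC1O[Si](CC)(CC)CC
F7 | step 19 | (3R,5aR,6R,7S,9aR)-2,2,5a,7-tetramethyl-6-{2-[(6R)-2,7,7-trimethyl-6-[2-(2-methyl-1,3-dioxolan-2-yl)ethyl]-3-[(triethylsilyl)oxy]cyclohepta-1,4-dien-1-yl]ethyl}-3,7-bis[(triethylsilyl)oxy]decahydro-1-benzoxepine | CC1=C(CC[C@@H]2[C@@]3(C)CC[C@@H](O[Si](CC)(CC)CC)C(C)(C)O[C@@H]3CC[C@]2(C)O[Si](CC)(CC)CC)C(C)(C)[C@H](CCC2(C)OCCO2)C=CC1O[Si](CC)(CC)CC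
F8 | step 19 | (3R,5aR,6R,7S,9aR)-6-{2-[(6R)-3-hydroxy-2,7,7-trimethyl-6-[2-(2-methyl-1,3-dioxolan-2-yl)ethyl]cyclohepta-1,4-dien-1-yl]ethyl}-2,2,5a,7-tetramethyldecahydro-1-benzoxepine-3,7-diol | CC1=C(CC[C@@H]2[C@@]3(C)CC[C@@H](O)C(C)(C)O[C@@H]3CC[C@]2(C)O)C(C)(C)[C@H](CCC2(C)OCCO2)C=CC1O
F9 | step 19 | (5R)-3-{2-[(3R,5aR,6R,7S,9aR)-3,7-dihydroxy-2,2,5a,7-tetramethyldecahydro-1-benzoxepin-6-yl]ethyl}-2,4,4-trimethyl-5-[2-(2-methyl-1,3-dioxolan-2-yl)ethyl]cyclohepta-2,6-dien-1-one | CC1=C(CC[C@@H]2[C@@]3(C)CC[C@@H](O)C(C)(C)O[C@@H]3CC[C@]2(C)O)C(C)(C)[C@H](CCC2(C)OCCO2)C=CC1=O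
F10 | step 5 | dimethyl {4-[(2R,3R)-3-{2-[(2R)-3,3-dimethyloxiran-2-yl]ethyl}-3-methyloxiran-2-yl]-2-oxobutyl}phosphonate | COP(=O)(OC)CC(=O)CC[C@H]1O[C@]1(C)CC[C@H]1OC1(C)C
F11 | step 5 | dimethyl {2,2,5a-trimethyl-7-oxo-3-[(triethylsilyl)oxy]decahydro-1-benzoxepin-6-yl}phosphonate with the C3, C5a and C9a configurations of 9 (C6 epimers) | COP(=O)(OC)C1[C@@]2(C)CC[C@@H](O[Si](CC)(CC)CC)C(C)(C)O[C@@H]2CCC1=O
F12 | step 5 | (3R,5aR,9aR)-6-[2-(benzyloxy)ethylidene]-2,2,5a-trimethyl-3-[(triethylsilyl)oxy]-3,4,5,5a,6,8,9,9a-octahydro-1-benzoxepin-7(2H)-one | O(Cc1ccccc1)CC=C1[C@@]2(C)CC[C@@H](O[Si](CC)(CC)CC)C(C)(C)O[C@@H]2CCC1=O
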